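**Retrosynthetic overview**

1. Target 32 comes from 31 by acidolysis of three tert-butyl esters and the C4 silyl ether; 31 comes from 30 by reductive removal of a C7 carboxyl group whose only role is to activate an ethylene surrogate.
2. Key disconnection: bonds C5–C6 and C1–C7 of the tetrahydrofuran ring (C1–O8–C5–C6–C7) are formed by [3+2] cycloaddition of the cyclic ester carbonyl ylide 29 (C1=O8(+)–C5(−)) with acrylate 28. Ylide 29 arises from the acyclic diazo triester 25 when the acyloxy carbonyl oxygen attacks a rhodium carbene at C5.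
3. Enabling feature: ketal carbon C1 carries two oxygens (O2, O8); O8 is also bonded to C5, which bears a carboxyl group; O2 is tied to C5 through C3–C4. The C1–O8–C5 bridge is therefore a latent ester carbonyl ylide, and C6–C7 is a bare CH2–CH2 unit (ethylene).
4. 25 comes from keto diol 19 (C3–C4 from di-tert-butyl D-tartrate, C5 from tert-butyl glyoxylate by a ketal enolate aldol) and acid 11 (Evans alkylation, then Johnson–Claisen for the E-trisubstituted alkene).
5. Ring order: a temporary 2,2-diphenyl-1,3-dioxolane (step 8, removed in step 11); then in step 16 first the 1,3-dioxane ring (C1–O2–C3–C4–C5–O8, ylide formation) and last the tetrahydrofuran ring (cycloaddition), which completes the 2,8-dioxabicyclo[3.2.1]octane.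

Key step: step 16

Remark on numbering: core atoms carry the locants of 2,8-dioxabicyclo[3.2.1]octane (C1 ketal carbon, O2, C3, C4, C5, C6, C7, O8) throughout, also in the acyclic precursors.

Remark on mixtures: 7 and 17 are carried as mixtures at a carbinol carbon that is destroyed one step later. 30 is drawn as the 7-exo carboxylate; its C7 epimer or a C6 regioisomer would give the same 31.

**Route**

Step 1
Reactants: 1 (R)-4-benzyl-3-propionyloxazolidin-2-one; 2 benzyl bromide
Product: 3 (R)-4-benzyl-3-[(S)-2-methyl-3-phenylpropanoyl]oxazolidin-2-one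
Conditions: NaN(SiMe3)2, THF, −78 °C; then 2, −78 → 0 °C
Reagents that add atoms: benzyl bromide (2), BrCc1ccccc1
Why: Evans asymmetric alkylation, in which the chelated Z sodium enolate is benzylated on the face opposite the C4 benzyl group of the (R)-auxiliary, which sets the (S) methyl-bearing stereocentre.

Step 2
Reactants: 3
Product: 4 (S)-2-methyl-3-phenylpropan-1-ol
Conditions: LiBH4, THF, 0 °C → rt; aqueous work-up
Reagents that add atoms: none
Why: Reductive cleavage of the N-acyl oxazolidinone by LiBH4 attacks only the exocyclic carbonyl and should leave the α-stereocentre untouched while releasing the auxiliary.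

Step 3
Reactants: 4
Product: 5 (S)-2-methyl-3-phenylpropanal
Conditions: Dess–Martin periodinane, pyridine, CH2Cl2, 0 °C; used crude at once
Reagents that add atoms: none
Why: Dess–Martin oxidation under buffered, non-basic conditions should give the α-branched aldehyde without enolisation.

Step 4
Reactants: 5; 6 isopropenylmagnesium bromide
Product: 7 (3RS,4S)-2,4-dimethyl-5-phenylpent-1-en-3-ol
Conditions: CH2=C(CH3)MgBr, THF, −78 °C; then H2O
Reagents that add atoms: isopropenylmagnesium bromide (6), CC(=C)[Mg]Br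
Why: Grignard 1,2-addition at low temperature; the carbinol configuration is irrelevant because step 5 converts this carbon into an alkene carbon.

Step 5
Reactants: 7; 8 triethyl orthoacetate
Product: 10 ethyl (4E,6S)-4,6-dimethyl-7-phenylhept-4-enoate, via mixed ketene acetal 9 (not isolated)
Conditions: CH3C(OEt)3 (excess), EtCO2H (cat.), 140 °C, EtOH distilled off
Reagents that add atoms: triethyl orthoacetate (8), CCOC(C)(OCC)OCC
Why: Johnson–Claisen rearrangement through a chair transition state with the branched substituent equatorial should give the E-trisubstituted alkene, and the (S) stereocentre is not involved.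

Step 6
Reactants: 10
Product: 11 (4E,6S)-4,6-dimethyl-7-phenylhept-4-enoic acid
Conditions: LiOH, THF/MeOH/H2O, rt; then 1 M HCl
Reagents that add atoms: lithium hydroxide, [Li+].[OH-]
Why: Saponification of an unhindered ethyl ester; the stereocentre is remote from the carbonyl and cannot epimerise.

Step 7
Reactants: 12 di-tert-butyl L-tartrate
Product: 13 tert-butyl glyoxylate
Conditions: H5IO6, Et2O, rt; distilled from P2O5 before use
Reagents that add atoms: none
Why: Periodate glycol cleavage (Malaprade reaction) of the 1,2-diol should give two molecules of the glyoxylate.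

Step 8
Reactants: 14 di-tert-butyl D-tartrate; 15 dimethoxydiphenylmethane
Product: 16 di-tert-butyl (4S,5S)-2,2-diphenyl-1,3-dioxolane-4,5-dicarboxylate
Conditions: 15, camphorsulfonic acid (cat.), toluene, 60 °C, reduced pressure (MeOH removed)
Reagents that add atoms: dimethoxydiphenylmethane (15), COC(OC)(c1ccccc1)c1ccccc1
Why: Acid-catalysed transketalisation ties O3 and O4 into a symmetric, base-stable dioxolane that can later be removed by hydrogenolysis without acid, so the tert-butyl esters survive.

Step 9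
Reactants: 16; 13
Product: 17 di-tert-butyl (4R,5S)-4-(2-tert-butoxy-1-hydroxy-2-oxoethyl)-2,2-diphenyl-1,3-dioxolane-4,5-dicarboxylate (both carbinol epimers)
Conditions: LiN(i-Pr)2, THF, −78 °C; then 13, −78 °C; AcOH quench at −78 °C
Reagents that add atoms: tert-butyl glyoxylate (13), CC(C)(C)OC(=O)C=O
Why: Aldol addition of the lithium ester enolate of a tartrate ketal, whose ring C–O bond lies near the nodal plane of the enolate so that β-elimination is slow at −78 °C; the aldehyde should enter anti to the neighbouring C3 ester, making the two ring esters cis and setting C4 as the target requires.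

Step 10
Reactants: 17
Product: 18 di-tert-butyl (4S,5S)-4-(2-tert-butoxy-2-oxoacetyl)-2,2-diphenyl-1,3-dioxolane-4,5-dicarboxylate
Conditions: Dess–Martin periodinane, CH2Cl2, rt
Reagents that add atoms: none
Why: Dess–Martin oxidation of the secondary α-hydroxy ester converges both carbinol epimers to one non-enolisable α-keto ester (C5 at the ketone level).

Step 11
Reactants: 18
Product: 19 tri-tert-butyl (1S,2S)-1,2-dihydroxy-3-oxopropane-1,2,3-tricarboxylate
Conditions: H2 (1 atm), Pd(OH)2/C, EtOAc, rt
Reagents that add atoms: none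
Why: Hydrogenolysis of the doubly benzylic C–O bonds of the diphenylmethylene ketal is a neutral deprotection that should leave the tert-butyl esters and the hindered keto group intact.

Step 12
Reactants: 19; 11
Product: 20 tri-tert-butyl (1S,2S)-1-{[(4E,6S)-4,6-dimethyl-7-phenylhept-4-enoyl]oxy}-2-hydroxy-3-oxopropane-1,2,3-tricarboxylate
Conditions: 11, EDC·HCl, DMAP (cat.), CH2Cl2, 0 °C → rt
Reagents that add atoms: (4E,6S)-4,6-dimethyl-7-phenylhept-4-enoic acid (11), C/C(=C\[C@@H](C)Cc1ccccc1)CCC(=O)O
Why: Steglich esterification should acylate the secondary C3 hydroxyl in preference to the tertiary C4 hydroxyl flanked by three carbonyl groups, which installs C1 at the ester oxidation level.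

Step 13
Reactants: 20; 21 p-toluenesulfonyl hydrazide
Product: 23 tri-tert-butyl (1S,2R)-3-diazo-1-{[(4E,6S)-4,6-dimethyl-7-phenylhept-4-enoyl]oxy}-2-hydroxypropane-1,2,3-tricarboxylate, via tosylhydrazone 22 (not isolated)
Conditions: TsNHNH2, MgSO4, THF, 50 °C; then DBU, CH2Cl2, 0 °C → rt
Reagents that add atoms: p-toluenesulfonyl hydrazide (21), Cc1ccc(cc1)S(=O)(=O)NN
Why: Bamford–Stevens sequence, in which the activated α-keto ester carbonyl condenses with the hydrazide and base-induced loss of sulfinate gives the ester-stabilised diazo compound at C5.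

Step 14
Reactants: 23; 24 N-(trimethylsilyl)imidazole
Product: 25 tri-tert-butyl (1S,2R)-3-diazo-1-{[(4E,6S)-4,6-dimethyl-7-phenylhept-4-enoyl]oxy}-2-(trimethylsilyloxy)propane-1,2,3-tricarboxylate
Conditions: 24, CH2Cl2, rt → 40 °C
Reagents that add atoms: N-(trimethylsilyl)imidazole (24), C[Si](C)(C)n1ccnc1
Why: Neutral silylation of the tertiary C4 alcohol is compatible with the diazo group, removes the O–H that could quench the carbene or ylide, and installs the bulky group that controls the face of the key step.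

Step 15
Reactants: 26 acryloyl chloride; 27 N-hydroxyphthalimide
Product: 28 N-(acryloyloxy)phthalimide
Conditions: Et3N, CH2Cl2, 0 °C
Reagents that add atoms: acryloyl chloride (26), C=CC(Cl)=O
Why: O-acylation of the N-hydroxy imide gives an electron-poor acrylate whose carboxyl group is a redox-active ester, that is, an ethylene surrogate with a traceless activating group.

Step 16
Reactants: 25; 28
Product: 30 tri-tert-butyl (1S,3S,4S,5R,7S)-1-[(3E,5S)-3,5-dimethyl-6-phenylhex-3-en-1-yl]-7-{[(1,3-dioxoisoindolin-2-yl)oxy]carbonyl}-4-(trimethylsilyloxy)-2,8-dioxabicyclo[3.2.1]octane-3,4,5-tricarboxylate, via carbonyl ylide 29 (not isolated)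
Conditions: Rh2(OAc)4 (5 mol %), 28 (3 equiv), benzene, reflux, slow addition of 25
Reagents that add atoms: N-(acryloyloxy)phthalimide (28), C=CC(=O)ON1C(=O)c2ccccc2C1=O
Why: Rh2(OAc)4 converts the diazo ester into a rhodium carbene at C5, and the carbonyl oxygen of the C3 acyloxy group (the future O8) adds to it to give the six-membered ester carbonyl ylide 29, which closes the 1,3-dioxane ring C1–O2–C3–C4–C5–O8 by O8–C5 bond formation (six-ring cyclisation of a tethered carbonyl onto a metal carbene); the ylide C1=O8(+)–C5(−) then adds suprafacially to the C=C bond of 28 in a concerted [3+2] (π4s+π2s) cycloaddition that forms C5–C6 and C1–C7 and so closes the tetrahydrofuran ring last. The closest known reaction type is the tandem carbonyl ylide formation/1,3-dipolar cycloaddition of ester-derived six-membered carbonyl ylides with electron-poor alkenes and alkynes, an established entry to 2,8-dioxabicyclo[3.2.1]octanes. C1 and C5 are created together and are necessarily cis-bridged, so only the face of the ylide matters: in the half-chair of 29 the C3 ester is pseudoequatorial and the cis C4–OSiMe3 group pseudoaxial, and 28 should add to the opposite face (the face of C3–H), which gives (1S,5R) from (3S,4R). The enolate-like C5 terminus should bond to the β-carbon of the acrylate (carboxyl at C7); this regiochemistry and the exo/endo outcome at C7 are of no consequence because step 17 removes the carboxyl group. The step needs chemoselectivity for six-ring ylide formation over carbene 1,2-shift, cyclopropanation, C–H insertion and five-ring ylide formation at the hindered C3 tert-butyl ester; this is secured by the quaternary C4 (no β-hydrogen), the unhindered acyloxy carbonyl and slow addition of 25 into excess 28. The electron-rich trisubstituted side-chain alkene is electronically mismatched with the nucleophilic ylide and cannot reach it intramolecularly.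

Step 17
Reactants: 30
Product: 31 tri-tert-butyl (1S,3S,4S,5R)-1-[(3E,5S)-3,5-dimethyl-6-phenylhex-3-en-1-yl]-4-(trimethylsilyloxy)-2,8-dioxabicyclo[3.2.1]octane-3,4,5-tricarboxylate
Conditions: Ru(bpy)3Cl2·6H2O (1 mol %), Hantzsch ester (1.5 equiv), t-BuSH (1 equiv), THF/H2O 9:1, blue LEDs, rt
Reagents that add atoms: none
Why: Photoredox reductive decarboxylation of the N-acyloxyphthalimide (Barton-type): single-electron reduction, N–O fragmentation and loss of CO2 give a C7 radical that does not undergo β-C–O scission and should be quenched by the thiol faster than it can cyclise onto the side-chain alkene, which erases the C7 stereocentre.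

Step 18
Reactants: 31
Product: 32 (1S,3S,4S,5R)-1-[(3E,5S)-3,5-dimethyl-6-phenylhex-3-en-1-yl]-4-hydroxy-2,8-dioxabicyclo[3.2.1]octane-3,4,5-tricarboxylic acid
Conditions: CF3CO2H/CH2Cl2 (1:4), 0 °C → rt; reverse-phase purification
Reagents that add atoms: none
Why: Acidolysis removes the three tert-butyl esters (as isobutene) and the silyl ether in one operation, the bicyclic ketal being the acid-stable thermodynamic form; a short reaction time in dilute acid should spare the trisubstituted alkene, and no stereocentre is touched.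

**Compound list**

1 | (R)-4-benzyl-3-propionyloxazolidin-2-one | CCC(=O)N1[C@H](Cc2ccccc2)COC1=O | starting material
2 | benzyl bromide | BrCc1ccccc1 | starting material
3 | (R)-4-benzyl-3-[(S)-2-methyl-3-phenylpropanoyl]oxazolidin-2-one | C[C@@H](Cc1ccccc1)C(=O)N1[C@H](Cc2ccccc2)COC1=O | intermediate
4 | (S)-2-methyl-3-phenylpropan-1-ol | C[C@@H](Cc1ccccc1)CO | intermediate
5 | (S)-2-methyl-3-phenylpropanal | C[C@@H](Cc1ccccc1)C=O | intermediate
6 | isopropenylmagnesium bromide | CC(=C)[Mg]Br | starting material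
7 | (3RS,4S)-2,4-dimethyl-5-phenylpent-1-en-3-ol | C[C@@H](Cc1ccccc1)C(O)C(C)=C | intermediate
8 | triethyl orthoacetate | CCOC(C)(OCC)OCC | starting material
9 | 1-ethoxy-1-{[(4S)-2,4-dimethyl-5-phenylpent-1-en-3-yl]oxy}ethene (mixed ketene acetal) | C[C@@H](Cc1ccccc1)C(OC(=C)OCC)C(C)=C | intermediate
10 | ethyl (4E,6S)-4,6-dimethyl-7-phenylhept-4-enoate | C/C(=C\[C@@H](C)Cc1ccccc1)CCC(=O)OCC | intermediate
11 | (4E,6S)-4,6-dimethyl-7-phenylhept-4-enoic acid | C/C(=C\[C@@H](C)Cc1ccccc1)CCC(=O)O | intermediate
12 | di-tert-butyl L-tartrate (2R,3R) | CC(C)(C)OC(=O)[C@H](O)[C@@H](O)C(=O)OC(C)(C)C | starting material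
13 | tert-butyl glyoxylate | CC(C)(C)OC(=O)C=O | intermediate
14 | di-tert-butyl D-tartrate (2S,3S) | CC(C)(C)OC(=O)[C@@H](O)[C@H](O)C(=O)OC(C)(C)C | starting material
15 | dimethoxydiphenylmethane | COC(OC)(c1ccccc1)c1ccccc1 | starting material
16 | di-tert-butyl (4S,5S)-2,2-diphenyl-1,3-dioxolane-4,5-dicarboxylate | CC(C)(C)OC(=O)[C@H]1OC(c2ccccc2)(c2ccccc2)O[C@@H]1C(=O)OC(C)(C)C | intermediate
17 | di-tert-butyl (4R,5S)-4-(2-tert-butoxy-1-hydroxy-2-oxoethyl)-2,2-diphenyl-1,3-dioxolane-4,5-dicarboxylate (carbinol epimers) | CC(C)(C)OC(=O)C(O)[C@@]1(C(=O)OC(C)(C)C)OC(c2ccccc2)(c2ccccc2)O[C@@H]1C(=O)OC(C)(C)C | intermediate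
18 | di-tert-butyl (4S,5S)-4-(2-tert-butoxy-2-oxoacetyl)-2,2-diphenyl-1,3-dioxolane-4,5-dicarboxylate | CC(C)(C)OC(=O)C(=O)[C@@]1(C(=O)OC(C)(C)C)OC(c2ccccc2)(c2ccccc2)O[C@@H]1C(=O)OC(C)(C)C | intermediate
19 | tri-tert-butyl (1S,2S)-1,2-dihydroxy-3-oxopropane-1,2,3-tricarboxylate | CC(C)(C)OC(=O)C(=O)[C@](O)(C(=O)OC(C)(C)C)[C@H](O)C(=O)OC(C)(C)C | intermediate
20 | tri-tert-butyl (1S,2S)-1-{[(4E,6S)-4,6-dimethyl-7-phenylhept-4-enoyl]oxy}-2-hydroxy-3-oxopropane-1,2,3-tricarboxylate | C/C(=C\[C@@H](C)Cc1ccccc1)CCC(=O)O[C@H](C(=O)OC(C)(C)C)[C@@](O)(C(=O)OC(C)(C)C)C(=O)C(=O)OC(C)(C)C | intermediate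
21 | p-toluenesulfonyl hydrazide | Cc1ccc(cc1)S(=O)(=O)NN | starting material
22 | 3-(p-toluenesulfonylhydrazone) of 20 | C/C(=C\[C@@H](C)Cc1ccccc1)CCC(=O)O[C@H](C(=O)OC(C)(C)C)[C@@](O)(C(=O)OC(C)(C)C)C(=NNS(=O)(=O)c1ccc(C)cc1)C(=O)OC(C)(C)C | intermediate
23 | tri-tert-butyl (1S,2R)-3-diazo-1-{[(4E,6S)-4,6-dimethyl-7-phenylhept-4-enoyl]oxy}-2-hydroxypropane-1,2,3-tricarboxylate | C/C(=C\[C@@H](C)Cc1ccccc1)CCC(=O)O[C@H](C(=O)OC(C)(C)C)[C@@](O)(C(=O)OC(C)(C)C)C(=[N+]=[N-])C(=O)OC(C)(C)C | intermediate
24 | N-(trimethylsilyl)imidazole | C[Si](C)(C)n1ccnc1 | starting material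
25 | tri-tert-butyl (1S,2R)-3-diazo-1-{[(4E,6S)-4,6-dimethyl-7-phenylhept-4-enoyl]oxy}-2-(trimethylsilyloxy)propane-1,2,3-tricarboxylate | C/C(=C\[C@@H](C)Cc1ccccc1)CCC(=O)O[C@H](C(=O)OC(C)(C)C)[C@@](O[Si](C)(C)C)(C(=O)OC(C)(C)C)C(=[N+]=[N-])C(=O)OC(C)(C)C | intermediate
26 | acryloyl chloride | C=CC(Cl)=O | starting material
27 | N-hydroxyphthalimide | O=C1c2ccccc2C(=O)N1O | starting material
28 | N-(acryloyloxy)phthalimide | C=CC(=O)ON1C(=O)c2ccccc2C1=O | intermediate
29 | cyclic ester carbonyl ylide from 25 (ring C1(=O8+)–O2–C3H(CO2tBu)–C4(OSiMe3)(CO2tBu)–C5(−)(CO2tBu), side chain on C1, C3 and C4 as in 25) | C/C(=C\[C@@H](C)Cc1ccccc1)CCC1=[O+][C-](C(=O)OC(C)(C)C)[C@](O[Si](C)(C)C)(C(=O)OC(C)(C)C)[C@@H](C(=O)OC(C)(C)C)O1 | intermediate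
30 | tri-tert-butyl (1S,3S,4S,5R,7S)-1-[(3E,5S)-3,5-dimethyl-6-phenylhex-3-en-1-yl]-7-{[(1,3-dioxoisoindolin-2-yl)oxy]carbonyl}-4-(trimethylsilyloxy)-2,8-dioxabicyclo[3.2.1]octane-3,4,5-tricarboxylate | C/C(=C\[C@@H](C)Cc1ccccc1)CC[C@@]12[C@@H](C(=O)ON3C(=O)c4ccccc4C3=O)C[C@@](C(=O)OC(C)(C)C)(O1)[C@](O[Si](C)(C)C)(C(=O)OC(C)(C)C)[C@@H](C(=O)OC(C)(C)C)O2 | intermediate
31 | tri-tert-butyl (1S,3S,4S,5R)-1-[(3E,5S)-3,5-dimethyl-6-phenylhex-3-en-1-yl]-4-(trimethylsilyloxy)-2,8-dioxabicyclo[3.2.1]octane-3,4,5-tricarboxylate | C/C(=C\[C@@H](C)Cc1ccccc1)CC[C@@]12CC[C@@](C(=O)OC(C)(C)C)(O1)[C@](O[Si](C)(C)C)(C(=O)OC(C)(C)C)[C@@H](C(=O)OC(C)(C)C)O2 | intermediate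
32 | (1S,3S,4S,5R)-1-[(3E,5S)-3,5-dimethyl-6-phenylhex-3-en-1-yl]-4-hydroxy-2,8-dioxabicyclo[3.2.1]octane-3,4,5-tricarboxylic acid | C/C(=C\[C@@H](C)Cc1ccccc1)CC[C@@]12CC[C@@](C(=O)O)(O1)[C@](O)(C(=O)O)[C@@H](C(=O)O)O2 | target

**Step count and risks**

Total step count: 18. Longest linear sequence: 12 steps (steps 1–6, 12–14, 16–18, from 1 to 32).

Steps most likely to fail:

Step 16 (key step). The ylide may not be intercepted: a 1,4-proton shift from the side-chain CH2 next to C1, or carbene side reactions, could outrun cycloaddition with the acrylate, or the facial selectivity could erode. Fallback: setting out from 25, the same Rh2(OAc)4-mediated ylide generation is run with phenyl vinyl sulfone, a stronger commercial dipolarophile of the same known class. This should give tri-tert-butyl (1S,3S,4S,5R,7S)-1-[(3E,5S)-3,5-dimethyl-6-phenylhex-3-en-1-yl]-7-(phenylsulfonyl)-4-(trimethylsilyloxy)-2,8-dioxabicyclo[3.2.1]octane-3,4,5-tricarboxylate F1. Reductive desulfonylation with Na(Hg) and Na2HPO4 in MeOH/THF at −20 °C (anionic rather than radical removal of the activating group) comes back to the route at 31.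

Step 13. Condensation at the neopentyl-type C5 ketone may be slow, and base could trigger retro-Claisen cleavage of the C4–C5 bond before the diazo group is formed. Fallback: setting out from 20, condensation with hydrazine hydrate (1 equiv, AcOH cat., EtOH, 0 °C) should give the free hydrazone, tri-tert-butyl (1S,2R)-1-{[(4E,6S)-4,6-dimethyl-7-phenylhept-4-enoyl]oxy}-3-hydrazinylidene-2-hydroxypropane-1,2,3-tricarboxylate F2. Dehydrogenation with MnO2 (CH2Cl2, 0 °C), an oxidative rather than an eliminative route to the diazo group, comes back at 23.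

Step 9. The lithium enolate may undergo β-elimination (opening of the dioxolane) before C–C bond formation, or the aldehyde may attack the wrong face. Fallback: setting out from 16, the enolate is trapped at −78 °C (LiN(i-Pr)2 in the presence of Me3SiCl) as the isolable silyl ketene acetal, tert-butyl (5S)-4-[tert-butoxy(trimethylsilyloxy)methylidene]-2,2-diphenyl-1,3-dioxolane-5-carboxylate F3, which can no longer eliminate. A Mukaiyama aldol addition to 13 (BF3·OEt2, CH2Cl2, −78 °C) comes back at 17.

Further compounds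
F1 | step 16 | tri-tert-butyl (1S,3S,4S,5R,7S)-1-[(3E,5S)-3,5-dimethyl-6-phenylhex-3-en-1-yl]-7-(phenylsulfonyl)-4-(trimethylsilyloxy)-2,8-dioxabicyclo[3.2.1]octane-3,4,5-tricarboxylate | C/C(=C\[C@@H](C)Cc1ccccc1)CC[C@@]12[C@@H](S(=O)(=O)c3ccccc3)C[C@@](C(=O)OC(C)(C)C)(O1)[C@](O[Si](C)(C)C)(C(=O)OC(C)(C)C)[C@@H](C(=O)OC(C)(C)C)O2
F2 | step 13 | tri-tert-butyl (1S,2R)-1-{[(4E,6S)-4,6-dimethyl-7-phenylhept-4-enoyl]oxy}-3-hydrazinylidene-2-hydroxypropane-1,2,3-tricarboxylate | C/C(=C\[C@@H](C)Cc1ccccc1)CCC(=O)O[C@H](C(=O)OC(C)(C)C)[C@@](O)(C(=O)OC(C)(C)C)C(=NN)C(=O)OC(C)(C)C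
F3 | step 9 | tert-butyl (5S)-4-[tert-butoxy(trimethylsilyloxy)methylidene]-2,2-diphenyl-1,3-dioxolane-5-carboxylate | CC(C)(C)OC(O[Si](C)(C)C)=C1OC(c2ccccc2)(c2ccccc2)O[C@@H]1C(=O)OC(C)(C)C
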